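**Retrosynthetic overview**

1. The core is numbered as a bicyclo[3.3.1]nonane-2,4,9-trione: C1 (benzoyl), C2, C3 (shared with the cyclopentanone), C4, C5 (geranyl), C6, C7, C8 (CMe2), C9. The last step makes C2–C3 and C1–C8 together from bicyclic diketone 21, a cycloheptanone fused to a 2,2-dimethylcyclopentanone. In 21 the C9–C1–C2 unit sits on C5 as a 5-acyl-6-phenyl-1,3-dioxin-4-one and C8 sits on C7 as a tertiary silyl ether.
2. Enabling feature: C1 is flanked by three carbonyls (C2, C9, benzoyl) and is next to the gem-dimethyl carbon C8. On the seven-membered ring C3–C4–C5–C6–C7–CH2–CH the C5 acyl arm, the C7 CMe2–O group and the C3–H are 1,3-syn, so C2 is an acyl donor held over the C3 enolate and C8 is a tertiary cation held over C1.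
3. 21 comes from thioester 17 and a zincated dioxinone (Fukuyama coupling). 17 comes from bridged δ-lactone 15, a temporary ring (C9 carboxyl to the oxygen on C8) that forces geranyl onto the correct face of C5 and then releases both the acyl donor and the cation precursor.
4. The lactone comes from cycloheptanone β-keto ester 12, made by diazoacetate ring expansion of cis-hydrindanedione 10. 10 comes from a Danheiser (3+2) annulation and Tamao–Fleming oxidation on (R)-5-isopropenylcyclohex-2-enone, itself from a rhodium-catalysed asymmetric conjugate addition to cyclohexenone.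
5. Ring order: cyclohexanone (bought), cyclopentanone, ring expansion to the cycloheptanone, temporary lactone, temporary dioxinone (bought), then the triketone ring and the second carbocycle of the cage in the last step.

Key step: step 12

Remark: intermediates are named on decahydroazulene locants (C7 of the azulene is the future C5, C8 the future C4, C8a the future C3, C5 the future C7); 2,2-dimethyl-6-phenyl-4H-1,3-dioxin-4-one 18 is taken as a purchasable building block.

**Route**

Step 1
Reactants: 1 cyclohex-2-en-1-one; 2 potassium trifluoro(prop-1-en-2-yl)borate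
Product: 3 (R)-3-(prop-1-en-2-yl)cyclohexan-1-one
Conditions: [Rh(cod)2]PF6 (3 mol%), (R)-BINAP, toluene/H2O, 105 °C
Reagents that add atoms: none
Why: Rhodium-catalysed asymmetric 1,4-addition of an alkenylboron reagent to a cyclic enone (Hayashi–Miyaura reaction) should be highly enantioselective, the (R)-BINAP complex delivering the isopropenyl group to the enone face that sets the (R) centre, the future C7.

Step 2
Reactants: 3 (R)-3-(prop-1-en-2-yl)cyclohexan-1-one
Product: 5 (R)-5-(prop-1-en-2-yl)cyclohex-2-en-1-one, via silyl enol ether 4 (not isolated)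
Conditions: LiN(i-Pr)2, Me3SiCl (in situ quench), THF, −78 °C; then Pd(OAc)2, MeCN, 25 °C
Reagents that add atoms: none
Why: Kinetic deprotonation should occur mainly at the α-methylene remote from the substituent, and Saegusa–Ito oxidation of silyl enol ether 4 then gives the 5-substituted enone without touching the stereocentre (the minor regioisomer would give an achiral dienone that is separated).

Step 3
Reactants: 6 3-methylbuta-1,2-diene; 7 benzyl(chloro)dimethylsilane
Product: 8 benzyl(dimethyl)(3-methylbuta-1,2-dien-1-yl)silane
Conditions: n-BuLi, THF, −78 → −20 °C; then 7, −78 → 0 °C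
Reagents that add atoms: none
Why: Lithiation of the terminal allenic C–H of 1,1-dimethylallene and silylation at that carbon is the usual route to 1-silylallenes, and the benzyl group on silicon is chosen so that the silane can later be oxidised without a peracid.

Step 4
Reactants: 5 (R)-5-(prop-1-en-2-yl)cyclohex-2-en-1-one; 8 benzyl(dimethyl)(3-methylbuta-1,2-dien-1-yl)silane
Product: 9 cis-fused 2-[benzyl(dimethyl)silyl]-3,3-dimethyl-5-(prop-1-en-2-yl)-3,3a,4,5,6,7a-hexahydroinden-7-one
Conditions: TiCl4, CH2Cl2, −78 °C
Reagents that add atoms: none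
Why: Danheiser (3+2) annulation, in which the CMe2 terminus of the allenylsilane adds to the β-carbon anti to the isopropenyl group (axial attack, as in the annulation of carvone) and 1,2-silyl shift with closure onto the titanium enolate gives the cis-fused cyclopentene, so two stereocentres are set relative to the first.

Step 5
Reactants: 9 cis-fused bicyclic vinylsilane
Product: 10 cis-fused 3,3-dimethyl-5-(prop-1-en-2-yl)hexahydro-1H-indene-2,7-dione
Conditions: Bu4NF, THF, 0 °C; then H2O2, KHCO3, MeOH, 25 °C
Reagents that add atoms: hydrogen peroxide, OO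
Why: Tamao–Fleming oxidation, in which fluoride cleaves the benzyl–silicon bond and basic peroxide converts the alkenylsilane into the enol and hence the cyclopentanone, leaves the 1,1-disubstituted alkene untouched and changes no stereocentre.

Step 6
Reactants: 10 cis-fused hydrindanedione; 11 tert-butyl diazoacetate
Product: 12 tert-butyl 3,3-dimethyl-2,8-dioxo-5-(prop-1-en-2-yl)decahydroazulene-7-carboxylate
Conditions: BF3·OEt2, CH2Cl2, −20 → 0 °C
Reagents that add atoms: none
Why: Lewis-acid-promoted diazoacetate homologation (Tiffeneau–Demjanov-type ring expansion) should take place at the cyclohexanone and not at the hindered cyclopentanone, with migration of the less substituted α-methylene, to give the cycloheptanone β-keto ester whose new α-centre is freely epimerisable.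

Step 7
Reactants: 12 tert-butyl β-keto ester
Product: 13 bridged tricyclic diketo δ-lactone (C7 carbonyl joined through oxygen to the CMe2 carbon on C5, on the face opposite to the cyclopentanone)
Conditions: CF3SO3H (0.2 equiv), CH2Cl2, −20 → 0 °C
Reagents that add atoms: none
Why: Acid-catalysed hydro-acyloxylation of the alkene by the tert-butyl ester (lactonisation with loss of 2-methylpropene) can only occur when ester and CMe2 cation are cis, so the epimerisable ester centre is drawn into the bridged lactone, whereas capture by the ketone oxygen would need a strained bridgehead enol ether.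

Step 8
Reactants: 13 bridged diketo lactone; 14 geranyl bromide
Product: 15 bridged diketo lactone carrying geranyl on the bridgehead carbon between ketone and lactone carbonyl
Conditions: Cs2CO3, DMF, 0 → 25 °C
Reagents that add atoms: none
Why: C-alkylation of the β-keto lactone enolate by an allylic bromide (SN2) sets the quaternary centre (future C5) unambiguously, because the carbon is a bridgehead with a single open position, which leaves the carbonyl arm cis to the CMe2–O carbon and geranyl on the cyclopentanone face.

Step 9
Reactants: 15 geranylated bridged lactone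
Product: 17 S-ethyl 7-geranyl-3,3-dimethyl-2,8-dioxo-5-[2-(trimethylsilyloxy)propan-2-yl]decahydroazulene-7-carbothioate, via hydroxy thioester 16 (not isolated)
Conditions: Me3Al, EtSH, CH2Cl2, 0 °C; then 2,6-lutidine, Me3SiOTf, −78 °C
Reagents that add atoms: ethanethiol, CCS; trimethylsilyl trifluoromethanesulfonate, C[Si](C)(C)OS(=O)(=O)C(F)(F)F
Why: Dimethylaluminium ethanethiolate opens lactones by acyl–oxygen cleavage to thioesters, and immediate silylation of the released tertiary alkoxide prevents relactonisation, with no stereocentre touched.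

Step 10
Reactants: 18 2,2-dimethyl-6-phenyl-4H-1,3-dioxin-4-one
Product: 19 5-iodo-2,2-dimethyl-6-phenyl-4H-1,3-dioxin-4-one
Conditions: N-iodosuccinimide, AcOH, 25 °C
Reagents that add atoms: N-iodosuccinimide, O=C1CCC(=O)N1I
Why: Electrophilic iodination at C5 of a 1,3-dioxin-4-one, the nucleophilic α-carbon of its enol ether, is an established halogenation and creates no stereocentre.

Step 11
Reactants: 17 silyloxy thioester; 19 5-iodo-2,2-dimethyl-6-phenyl-4H-1,3-dioxin-4-one
Product: 21 7-[(2,2-dimethyl-4-oxo-6-phenyl-4H-1,3-dioxin-5-yl)carbonyl]-7-geranyl-3,3-dimethyl-5-[2-(trimethylsilyloxy)propan-2-yl]octahydroazulene-2,8-dione, via alkenylzinc chloride 20 (not isolated)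
Conditions: 19, i-PrMgCl·LiCl, THF, −40 °C; ZnCl2; then 17, PdCl2(PPh3)2 (5 mol%), THF/toluene, 25 °C
Reagents that add atoms: none
Why: Fukuyama coupling of a thioester with the alkenylzinc reagent obtained by iodine–magnesium exchange and transmetallation gives the ketone under conditions that tolerate the free ketones, the silyl ether and the alkenes, and forms no stereocentre.

Step 12
Reactants: 21 acyl-dioxinone diketone
Product: 23 CNP0110281.1, via benzoyl-dione 22 (not isolated)
Conditions: LiN(SiMe3)2 (3 equiv), THF, −78 → 0 °C; then HCO2H (excess), 25 °C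
Reagents that add atoms: none
Why: Proposed new method: LiN(SiMe3)2 forms the enolate at the ring-fusion carbon C3 (the only α-hydrogen of the C4 ketone), C3 attacks the dioxinone carbonyl C2 that the C5 acyl arm holds under it, and collapse of the tetrahedral intermediate with loss of acetone gives the enolate of benzoyl-dione 22 in a transannular Claisen condensation; the closest known reactions are Claisen and Dieckmann condensations of ketone enolates with activated esters and the ring-opening of 1,3-dioxin-4-ones by heteroatom nucleophiles, which have not been combined with a carbon nucleophile in this way. Formic acid then protonates 22, removes the silyl group and ionises the tertiary C8–O bond, and the cation is captured by C1 of the enolised 2-benzoyl-1,3-dione, the bond by which cationic biomimetic cyclisations close this ring in the acylphloroglucinol family. The triketone ring (C1, C2, C3, C4, C5, C9) closes by 6-exo-trig attack of the enolate carbon on the ester-type carbonyl, the carbocycle (C1, C8, C7, C6, C5, C9) closes by attack of the enol carbon on the cation carbon, and the two bonds together complete the seven-membered ring C1–C2–C3–CH–CH2–C7–C8 of the homoadamantane. The new stereocentres C3 and C1 are controlled by the tether: the acyl arm on C5 and the CMe2 group on C7 lie on the cycloheptanone face opposite to the cyclopentanone (fixed by lactone 13 and by step 4), so C2 and C8 can only bond from that face and the cyclopentanone ends cis-fused. The step needs C- rather than O-acylation and attack at C2 rather than at the phenyl-bearing dioxinone carbon (lithium enolate, unhindered carbonyl against a fully substituted alkene carbon), C- rather than O-alkylation of the cation (enol ethers from O-attack re-ionise in formic acid and drain to the C–C bonded cage, and an isopropylidene formed by proton loss re-enters the same cation), and survival of the geranyl alkenes (weak acid, cation on the face remote from the chain).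

**Compound list**

1 | cyclohex-2-en-1-one | O=C1C=CCCC1 | starting material
2 | potassium trifluoro(prop-1-en-2-yl)borate | C=C(C)[B-](F)(F)F.[K+] | starting material
3 | (R)-3-(prop-1-en-2-yl)cyclohexan-1-one | O=C1C[C@H](C(C)=C)CCC1 | intermediate
4 | (R)-trimethyl{[5-(prop-1-en-2-yl)cyclohex-1-en-1-yl]oxy}silane (not isolated) | C[Si](C)(C)OC1=CCC[C@@H](C(C)=C)C1 | intermediate
5 | (R)-5-(prop-1-en-2-yl)cyclohex-2-en-1-one | O=C1C=CC[C@@H](C(C)=C)C1 | intermediate
6 | 3-methylbuta-1,2-diene | CC(C)=C=C | starting material
7 | benzyl(chloro)dimethylsilane | C[Si](C)(Cl)Cc1ccccc1 | starting material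
8 | benzyl(dimethyl)(3-methylbuta-1,2-dien-1-yl)silane | CC(C)=C=C[Si](C)(C)Cc1ccccc1 | intermediate
9 | cis-fused 2-[benzyl(dimethyl)silyl]-3,3-dimethyl-5-(prop-1-en-2-yl)-3,3a,4,5,6,7a-hexahydroinden-7-one; isopropenyl trans to the C3a–C3 bond | O=C1C[C@H](C(C)=C)C[C@H]2C(C)(C)C([Si](C)(C)Cc3ccccc3)=C[C@@H]12 | intermediate
10 | cis-fused 3,3-dimethyl-5-(prop-1-en-2-yl)hexahydro-1H-indene-2,7-dione; isopropenyl trans to the C3a–C3 bond | O=C1C[C@H](C(C)=C)C[C@H]2C(C)(C)C(=O)C[C@@H]12 | intermediate
11 | tert-butyl diazoacetate | [N-]=[N+]=CC(=O)OC(C)(C)C | starting material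
12 | tert-butyl 3,3-dimethyl-2,8-dioxo-5-(prop-1-en-2-yl)decahydroazulene-7-carboxylate; cis ring fusion, ester drawn cis to isopropenyl (epimerisable centre) | O=C1[C@H](C(=O)OC(C)(C)C)C[C@H](C(C)=C)C[C@H]2C(C)(C)C(=O)C[C@@H]12 | intermediate
13 | bridged tricyclic diketo δ-lactone: C7 carbonyl of 12 joined through oxygen to the CMe2 carbon on C5, bridge on the face opposite to the cyclopentanone | O=C1[C@H]2C[C@@H](C[C@H]3C(C)(C)C(=O)C[C@@H]13)C(C)(C)OC2=O | intermediate
14 | geranyl bromide, (E)-1-bromo-3,7-dimethylocta-2,6-diene | CC(C)=CCC/C(C)=C/CBr | starting material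
15 | lactone 13 with geranyl on the bridgehead carbon between ketone and lactone carbonyl | O=C1[C@@]2(C/C=C(\C)CCC=C(C)C)C[C@@H](C[C@H]3C(C)(C)C(=O)C[C@@H]13)C(C)(C)OC2=O | intermediate
16 | S-ethyl 7-geranyl-5-(2-hydroxypropan-2-yl)-3,3-dimethyl-2,8-dioxodecahydroazulene-7-carbothioate (not isolated) | O=C1[C@](C/C=C(\C)CCC=C(C)C)(C(=O)SCC)C[C@@H](C[C@H]2C(C)(C)C(=O)C[C@@H]12)C(C)(C)O | intermediate
17 | S-ethyl 7-geranyl-3,3-dimethyl-2,8-dioxo-5-[2-(trimethylsilyloxy)propan-2-yl]decahydroazulene-7-carbothioate | O=C1[C@](C/C=C(\C)CCC=C(C)C)(C(=O)SCC)C[C@@H](C[C@H]2C(C)(C)C(=O)C[C@@H]12)C(C)(C)O[Si](C)(C)C | intermediate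
18 | 2,2-dimethyl-6-phenyl-4H-1,3-dioxin-4-one | O=C1C=C(c2ccccc2)OC(C)(C)O1 | starting material
19 | 5-iodo-2,2-dimethyl-6-phenyl-4H-1,3-dioxin-4-one | O=C1C(I)=C(c2ccccc2)OC(C)(C)O1 | intermediate
20 | chloro(2,2-dimethyl-4-oxo-6-phenyl-4H-1,3-dioxin-5-yl)zinc (not isolated) | O=C1C([Zn]Cl)=C(c2ccccc2)OC(C)(C)O1 | intermediate
21 | 7-[(2,2-dimethyl-4-oxo-6-phenyl-4H-1,3-dioxin-5-yl)carbonyl]-7-geranyl-3,3-dimethyl-5-[2-(trimethylsilyloxy)propan-2-yl]octahydroazulene-2,8-dione; acyl arm cis to the C5 substituent, geranyl on the cyclopentanone face | O=C1[C@](C/C=C(\C)CCC=C(C)C)(C(=O)C3=C(c4ccccc4)OC(C)(C)OC3=O)C[C@@H](C[C@H]2C(C)(C)C(=O)C[C@@H]12)C(C)(C)O[Si](C)(C)C | intermediate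
22 | bridged tricyclic 2-benzoyl-1,3-dione (enol form) with the C2–C3 bond formed and C8 still a CMe2–OSiMe3 group on C7 (not isolated) | CC(C)=CCC/C(C)=C/C[C@@]12C[C@H](C(C)(C)O[Si](C)(C)C)C[C@H]3C(C)(C)C(=O)C[C@]3(C1=O)C(O)=C(C(=O)c1ccccc1)C2=O | intermediate
23 | CNP0110281.1 | CC(C)=CCC/C(C)=C/C[C@@]12C[C@H]3C[C@H]4C(C)(C)C(=O)C[C@]4(C1=O)C(=O)[C@@](C(=O)c1ccccc1)(C2=O)C3(C)C | target

**Step count and risks**

Total step count: 12 (ten in the main line, plus step 3 for allenylsilane 8 and step 10 for iodide 19).
Longest linear sequence: 10 steps (1, 2, 4, 5, 6, 7, 8, 9, 11, 12).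

Steps most likely to fail:

1. Step 12 (proposed new method). What may go wrong: O-acylation of the enolate or attack at the phenyl-bearing dioxinone carbon in the base stage, and acid-induced cyclisation or solvolysis of the geranyl chain competing with ionisation at C8. Fallback with known chemistry, setting out from 21: heating with pentafluorophenol in toluene (110 °C) opens the dioxinone by loss of acetone and capture of the acylketene, giving pentafluorophenyl ester F1. MgBr2·OEt2 and i-Pr2NEt in CH2Cl2 (soft-enolisation Claisen condensation of a ketone with an activated aryl ester) then close the C2–C3 bond to give 22, which is isolated. 22 is cyclised in a separate operation with HCO2H or, if the geranyl chain suffers, with catalytic Me3SiOTf and 2,6-di-tert-butyl-4-methylpyridine at −78 °C. The fallback rejoins the route at 22 and ends at 23.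

2. Step 8. What may go wrong: insufficient enolisation at the bridgehead carbon (poor overlap with both carbonyls), so that alkylation proceeds through the ketone enolates or not at all. Fallback, setting out from 12: the β-keto ester is geranylated before the lactone is closed (14, K2CO3, toluene, a chiral quaternary ammonium phase-transfer catalyst, 0 °C) to give quaternary tert-butyl ester F2, the epimer with the ester cis to isopropenyl, separated from the other if needed. F2 is then lactonised selectively at the 1,1-disubstituted alkene by cobalt-catalysed hydrogen-atom-transfer hydro-acyloxylation (Co(salen), C16H14CoN2O2; N-fluoro-2,4,6-trimethylpyridinium triflate; PhSiH3), the tert-butyl group leaving as 2-methylpropene. This returns to the route at 15.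

3. Step 11. What may go wrong: slow oxidative addition at the α-quaternary thioester and decarbonylation of the acylpalladium intermediate before transmetallation with the hindered alkenylzinc. Fallback, setting out from 17: Fukuyama reduction (Et3SiH, Pd/C, acetone) gives aldehyde F3. The 5-magnesiated dioxinone (from 19 and i-PrMgCl·LiCl, THF, −40 °C) adds to the aldehyde in preference to the two ketones to give carbinol F4, and oxidation with DMP (NaHCO3, CH2Cl2) returns to the route at 21.

Further compounds
F1 | step 12 | pentafluorophenyl 2-benzoyl-3-oxo-3-{7-geranyl-3,3-dimethyl-2,8-dioxo-5-[2-(trimethylsilyloxy)propan-2-yl]decahydroazulen-7-yl}propanoate (C-2 of the arm enolisable, configuration undefined) | O=C1[C@](C/C=C(\C)CCC=C(C)C)(C(=O)C(C(=O)c3ccccc3)C(=O)Oc4c(F)c(F)c(F)c(F)c4F)C[C@@H](C[C@H]2C(C)(C)C(=O)C[C@@H]12)C(C)(C)O[Si](C)(C)C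
F2 | step 8 | tert-butyl 7-geranyl-3,3-dimethyl-2,8-dioxo-5-(prop-1-en-2-yl)decahydroazulene-7-carboxylate (ester cis to isopropenyl) | O=C1[C@](C/C=C(\C)CCC=C(C)C)(C(=O)OC(C)(C)C)C[C@H](C(C)=C)C[C@H]2C(C)(C)C(=O)C[C@@H]12
F3 | step 11 | 7-geranyl-3,3-dimethyl-2,8-dioxo-5-[2-(trimethylsilyloxy)propan-2-yl]decahydroazulene-7-carbaldehyde | O=C1[C@](C/C=C(\C)CCC=C(C)C)(C=O)C[C@@H](C[C@H]2C(C)(C)C(=O)C[C@@H]12)C(C)(C)O[Si](C)(C)C
F4 | step 11 | 7-[(2,2-dimethyl-4-oxo-6-phenyl-4H-1,3-dioxin-5-yl)(hydroxy)methyl]-7-geranyl-3,3-dimethyl-5-[2-(trimethylsilyloxy)propan-2-yl]octahydroazulene-2,8-dione (either carbinol epimer) | O=C1[C@](C/C=C(\C)CCC=C(C)C)(C(O)C3=C(c4ccccc4)OC(C)(C)OC3=O)C[C@@H](C[C@H]2C(C)(C)C(=O)C[C@@H]12)C(C)(C)O[Si](C)(C)C
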